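The cyclohexa-2,5-dienone ring (C-1 carbonyl, C-2 allyl, C-3, quaternary C-4, C-5 methoxy, C-6) is cut into two three-carbon pieces: C-1–C-3 as a 2-allyl-3-methoxyacryloyl chloride and C-4–C-6 as a terminal propargylic methyl ether that carries the side chain. The key step exploits the vinylogous ester C-5(OMe)=C-6–C-1=O, which is a masked ynone plus methanol, and the enone β-carbon C-3. In one pot, acylation of the alkyne forms C-6–C-1, methoxide adds to C-5, and the resulting dienolate closes onto C-3 with loss of methoxide, forming C-3–C-4 and the quaternary stereocentre stereoconvergently under control of the adjacent methyl-bearing carbon.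

Key step: step 10

Remark: ring locants C-1 to C-6 are used as above, C-7 is the benzylic carbon and C-8 the methyl-bearing carbon; the carbinol centre made in step 5 is left uncontrolled because step 10 planarises it, and the sequential one-pot protocol of step 10 is taken as one operation.

Step 1
Reactants: 1 (4R)-4-benzyl-3-propanoyl-1,3-oxazolidin-2-one; 2 3,4-dimethoxybenzaldehyde
Product: 3 (4R)-4-benzyl-3-[(2R,3R)-3-(3,4-dimethoxyphenyl)-3-hydroxy-2-methylpropanoyl]-1,3-oxazolidin-2-one
Conditions: Bu2BOTf, i-Pr2NEt, CH2Cl2, 0 °C; then 2, −78 °C to 0 °C; pH 7 buffer, MeOH, H2O2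
Reagents that add atoms: none
Why: Evans syn-aldol reaction, in which the Z-boron enolate reacts through a Zimmerman–Traxler chair and the (R)-benzyl auxiliary selects the enolate face, so that C-7 and C-8 should both be set as R (syn).

Step 2
Reactants: 3 aldol adduct
Product: 4 (2R,3R)-3-(3,4-dimethoxyphenyl)-3-hydroxy-N-methoxy-N,2-dimethylpropanamide
Conditions: MeNHOMe·HCl, AlMe3, CH2Cl2, −20 °C to rt
Reagents that add atoms: N,O-dimethylhydroxylamine hydrochloride CNOC.Cl
Why: Weinreb transamidation by the aluminium amide, assisted by the free β-hydroxyl, should release the auxiliary without epimerising C-8.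

Step 3
Reactants: 4 hydroxy Weinreb amide
Product: 5 (2R,3R)-3-{[tert-butyl(dimethyl)silyl]oxy}-3-(3,4-dimethoxyphenyl)-N-methoxy-N,2-dimethylpropanamide
Conditions: TBSOTf, 2,6-lutidine, CH2Cl2, −78 °C to 0 °C
Reagents that add atoms: tert-butyldimethylsilyl triflate CC(C)(C)[Si](C)(C)OS(=O)(=O)C(F)(F)F
Why: Standard silylation of a secondary benzylic alcohol, which gives a bulky, base-stable ether that later serves as the large group for stereocontrol.

Step 4
Reactants: 5 silylated Weinreb amide
Product: 6 (2R,3R)-3-{[tert-butyl(dimethyl)silyl]oxy}-3-(3,4-dimethoxyphenyl)-2-methylpropanal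
Conditions: i-Bu2AlH, THF, −78 °C; Rochelle salt work-up; used at once
Reagents that add atoms: none
Why: Reduction of a Weinreb amide stops at the chelated tetrahedral intermediate, so the aldehyde should form without over-reduction, and the low temperature guards C-8.

Step 5
Reactants: 6 aldehyde
Product: 7 (4S,5R)-5-{[tert-butyl(dimethyl)silyl]oxy}-5-(3,4-dimethoxyphenyl)-4-methylpent-1-yn-3-ol (both C-3 epimers)
Conditions: HC≡CMgBr, THF, −78 °C to 0 °C; aq. NH4Cl
Reagents that add atoms: ethynylmagnesium bromide C#C[Mg]Br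
Why: Grignard addition of an acetylide to an aldehyde, whose new carbinol centre (the future C-4) needs no control.

Step 6
Reactants: 7 propargylic alcohol
Product: 8 tert-butyl{[(1R,2S)-1-(3,4-dimethoxyphenyl)-3-methoxy-2-methylpent-4-yn-1-yl]oxy}dimethylsilane (both C-3 epimers)
Conditions: Me3OBF4, 1,8-bis(dimethylamino)naphthalene, 4 Å MS, CH2Cl2, rt
Reagents that add atoms: trimethyloxonium tetrafluoroborate C[O+](C)C.F[B-](F)(F)F
Why: O-methylation with the Meerwein salt under non-basic conditions should avoid the 1,5-silyl migration that an alkoxide could trigger and leaves the terminal alkyne untouched.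

Step 7
Reactants: 9 methyl pent-4-enoate
Product: 11 methyl (2E)-2-(methoxymethylidene)pent-4-enoate, via sodium enolate 10 (not isolated)
Conditions: NaH, HCO2Me, MeOH (cat.), THF, 0 °C to rt; then Me2SO4, DMF, rt
Reagents that add atoms: methyl formate COC=O; dimethyl sulfate COS(=O)(=O)OC
Why: Crossed Claisen formylation followed by O-methylation of the ambident enolate with a hard electrophile in a polar aprotic medium, the standard entry to β-methoxyacrylates.

Step 8
Reactants: 11 β-methoxyacrylate ester
Product: 12 (2E)-2-(methoxymethylidene)pent-4-enoic acid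
Conditions: LiOH·H2O, THF/H2O, rt; then 1 M HCl to pH 3, 0 °C
Reagents that add atoms: lithium hydroxide [Li+].[OH-]
Why: Saponification, in which the vinylogous carbonate character of the ester slows but does not prevent acyl attack by hydroxide.

Step 9
Reactants: 12 β-methoxyacrylic acid
Product: 13 (2E)-2-(methoxymethylidene)pent-4-enoyl chloride
Conditions: (COCl)2, DMF (cat.), CH2Cl2, 0 °C to rt; volatiles removed, used crude
Reagents that add atoms: oxalyl chloride O=C(Cl)C(=O)Cl
Why: Acid chloride formation through the Vilsmeier-type chloroiminium catalyst, as established for 3-alkoxyacryloyl chlorides.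

Step 10
Reactants: 13 2-allyl-3-methoxyacryloyl chloride; 8 propargylic methyl ether
Product: 16 (4R)-4-[(1R,2R)-1-{[tert-butyl(dimethyl)silyl]oxy}-1-(3,4-dimethoxyphenyl)propan-2-yl]-4,5-dimethoxy-2-(prop-2-en-1-yl)cyclohexa-2,5-dien-1-one, via ynone 14 (not isolated), via bis(methoxyvinyl) ketone 15 (not isolated)
Conditions: PdCl2(PPh3)2 (2 mol%), CuI (4 mol%), Et3N (1.1 equiv), THF, rt; then NaOMe (2 equiv), 0 °C to rt; then LiN(SiMe3)2 (2 equiv), −78 °C to rt
Reagents that add atoms: sodium methoxide [Na+].[O-]C
Why: Proposed new method: acyl Sonogashira coupling joins the alkyne carbon C-6 to the acyl carbon C-1 to give ynone 14, methoxide then adds to its β-carbon C-5 (oxa-Michael) to give 15, and LiN(SiMe3)2 removes the γ-proton at C-4 so that the lithium dienolate closes onto C-3 and expels methoxide, which forms the C-3–C-4 bond and the dienone. The closest known reaction types are the one-pot coupling–addition–cyclocondensation sequences of ynones used for heterocycles and the addition–elimination of carbanions on β-alkoxy enones. The six-membered ring closes by a thermal disrotatory 6π electrocyclisation of the 2-oxidohexatriene (equivalently a 6-endo-trig vinylogous Michael addition), followed by E1cB loss of methoxide. The only new stereocentre, C-4, is controlled by C-8: allylic 1,3-strain holds the C-8 hydrogen in the dienolate plane, so C-3 should bond to the face that carries the methyl group, anti to the bulky silyloxybenzyl group, which corresponds to 4R. The step is stereoconvergent because both C-4 epimers of 8 and both enol ether geometries of 15 pass through the same planar dienolate, and the closure is driven by exchanging a lithium dienolate for lithium methoxide. It needs β-attack rather than carbonyl attack of methoxide on 14, which the soft ynone acceptor favours, and only the γ-carbon can reach C-3 through a six-membered transition state.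

Step 11
Reactants: 16 silyl ether dienone
Product: 17 (4R)-4-[(1R,2R)-1-(3,4-dimethoxyphenyl)-1-hydroxypropan-2-yl]-4,5-dimethoxy-2-(prop-2-en-1-yl)cyclohexa-2,5-dien-1-one
Conditions: HF·pyridine, pyridine, THF, 0 °C to rt; used without delay
Reagents that add atoms: none
Why: Buffered fluoride desilylation generates no alkoxide, which should keep the liberated C-7 hydroxyl from adding to the vinylogous ester carbon C-5.

Step 12
Reactants: 17 hydroxy dienone
Product: 18 (1R,2R)-1-(3,4-dimethoxyphenyl)-2-[(1R)-1,2-dimethoxy-4-oxo-5-(prop-2-en-1-yl)cyclohexa-2,5-dien-1-yl]propyl acetate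
Conditions: Ac2O, pyridine, DMAP (cat.), CH2Cl2, 0 °C to rt
Reagents that add atoms: acetic anhydride CC(=O)OC(C)=O
Why: DMAP-catalysed acetylation of the secondary benzylic alcohol proceeds with retention at C-7 and touches neither the dienone nor the enol ether.

Compound list
1 | (4R)-4-benzyl-3-propanoyl-1,3-oxazolidin-2-one | CCC(=O)N1[C@H](Cc2ccccc2)COC1=O | starting material
2 | 3,4-dimethoxybenzaldehyde | COc1ccc(C=O)cc1OC | starting material
3 | (4R)-4-benzyl-3-[(2R,3R)-3-(3,4-dimethoxyphenyl)-3-hydroxy-2-methylpropanoyl]-1,3-oxazolidin-2-one | O=C1OC[C@@H](Cc2ccccc2)N1C(=O)[C@H](C)[C@@H](O)c1ccc(OC)c(OC)c1 | intermediate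
4 | (2R,3R)-3-(3,4-dimethoxyphenyl)-3-hydroxy-N-methoxy-N,2-dimethylpropanamide | CON(C)C(=O)[C@H](C)[C@@H](O)c1ccc(OC)c(OC)c1 | intermediate
5 | (2R,3R)-3-{[tert-butyl(dimethyl)silyl]oxy}-3-(3,4-dimethoxyphenyl)-N-methoxy-N,2-dimethylpropanamide | CON(C)C(=O)[C@H](C)[C@@H](O[Si](C)(C)C(C)(C)C)c1ccc(OC)c(OC)c1 | intermediate
6 | (2R,3R)-3-{[tert-butyl(dimethyl)silyl]oxy}-3-(3,4-dimethoxyphenyl)-2-methylpropanal | O=C[C@H](C)[C@@H](O[Si](C)(C)C(C)(C)C)c1ccc(OC)c(OC)c1 | intermediate
7 | (4S,5R)-5-{[tert-butyl(dimethyl)silyl]oxy}-5-(3,4-dimethoxyphenyl)-4-methylpent-1-yn-3-ol, both C-3 epimers | C#CC(O)[C@H](C)[C@@H](O[Si](C)(C)C(C)(C)C)c1ccc(OC)c(OC)c1 | intermediate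
8 | tert-butyl{[(1R,2S)-1-(3,4-dimethoxyphenyl)-3-methoxy-2-methylpent-4-yn-1-yl]oxy}dimethylsilane, both C-3 epimers | C#CC(OC)[C@H](C)[C@@H](O[Si](C)(C)C(C)(C)C)c1ccc(OC)c(OC)c1 | intermediate
9 | methyl pent-4-enoate | C=CCCC(=O)OC | starting material
10 | sodium 2-(methoxycarbonyl)penta-1,4-dien-1-olate | [Na+].[O-]C=C(CC=C)C(=O)OC | intermediate (not isolated)
11 | methyl (2E)-2-(methoxymethylidene)pent-4-enoate | CO/C=C(\CC=C)C(=O)OC | intermediate
12 | (2E)-2-(methoxymethylidene)pent-4-enoic acid | CO/C=C(\CC=C)C(=O)O | intermediate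
13 | (2E)-2-(methoxymethylidene)pent-4-enoyl chloride | CO/C=C(\CC=C)C(=O)Cl | intermediate
14 | (1E,7S,8R)-8-{[tert-butyl(dimethyl)silyl]oxy}-8-(3,4-dimethoxyphenyl)-1,6-dimethoxy-7-methyl-2-(prop-2-en-1-yl)oct-1-en-4-yn-3-one, both C-6 epimers | CO/C=C(\CC=C)C(=O)C#CC(OC)[C@H](C)[C@@H](O[Si](C)(C)C(C)(C)C)c1ccc(OC)c(OC)c1 | intermediate (not isolated)
15 | (1E,7S,8R)-8-{[tert-butyl(dimethyl)silyl]oxy}-8-(3,4-dimethoxyphenyl)-1,5,6-trimethoxy-7-methyl-2-(prop-2-en-1-yl)octa-1,4-dien-3-one, both C-4 alkene isomers and both C-6 epimers | CO/C=C(\CC=C)C(=O)C=C(OC)C(OC)[C@H](C)[C@@H](O[Si](C)(C)C(C)(C)C)c1ccc(OC)c(OC)c1 | intermediate (not isolated)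
16 | (4R)-4-[(1R,2R)-1-{[tert-butyl(dimethyl)silyl]oxy}-1-(3,4-dimethoxyphenyl)propan-2-yl]-4,5-dimethoxy-2-(prop-2-en-1-yl)cyclohexa-2,5-dien-1-one | C=CCC1=C[C@@](OC)([C@H](C)[C@@H](O[Si](C)(C)C(C)(C)C)c2ccc(OC)c(OC)c2)C(OC)=CC1=O | intermediate
17 | (4R)-4-[(1R,2R)-1-(3,4-dimethoxyphenyl)-1-hydroxypropan-2-yl]-4,5-dimethoxy-2-(prop-2-en-1-yl)cyclohexa-2,5-dien-1-one | C=CCC1=C[C@@](OC)([C@H](C)[C@@H](O)c2ccc(OC)c(OC)c2)C(OC)=CC1=O | intermediate
18 | (1R,2R)-1-(3,4-dimethoxyphenyl)-2-[(1R)-1,2-dimethoxy-4-oxo-5-(prop-2-en-1-yl)cyclohexa-2,5-dien-1-yl]propyl acetate | C=CCC1=C[C@@](OC)([C@H](C)[C@@H](OC(C)=O)c2ccc(OC)c(OC)c2)C(OC)=CC1=O | target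

Total step count: 12. Longest linear sequence: 9 steps (steps 1 to 6, then 10 to 12).

Steps most likely to fail

Step 10. The ring closure may show poor facial selectivity at C-4. It may also stall at the open-chain stage, because addition–elimination on a β-methoxy enone is reversible, or be diverted by carbonyl attack of methoxide on the ynone. The fallback uses known chemistry and sets out from 8. Markovnikov hydration of the terminal alkyne with Ph3PAuNTf2 (cat.) in wet methanol would give the methyl ketone F1. C-acylation of its kinetic lithium enolate (LiN(SiMe3)2, THF, −78 °C, inverse addition) with 13 would give the β-diketone F2. Two equivalents of LDA would then form the β-diketone dianion, whose γ-carbon C-4 closes onto C-3 with loss of methoxide. This closure is driven by the stable diketone enolate and would give the cyclohexenedione F3. O-methylation (Me2SO4, K2CO3, acetone) and separation from the regioisomeric enol ether would bring the route back at 16.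

Step 11. The liberated C-7 hydroxyl may add to the vinylogous ester carbon C-5 and expel methanol, closing a fused tetrahydrofuran. The fallback sets out from 16 and never frees the hydroxyl: acetic anhydride with catalytic Bi(OTf)3 in MeCN at 0 °C exchanges the silyl group directly for acetyl. It comes back to the route at 18 and makes no new compound (F0).

Step 7. The ambident formyl ester enolate may be methylated on carbon, and the ester may self-condense during formylation. The fallback sets out from 9. Formylation with LDA and HCO2Me at −78 °C, with isolation, would give methyl 2-formylpent-4-enoate F4. Acetalisation with HC(OMe)3 and catalytic H2SO4 in MeOH would give the dimethyl acetal F5. Acid-catalysed thermal loss of methanol (TsOH cat., toluene, distillation) would form the enol ether without any enolate alkylation and come back to the route at 11.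

Further compounds
F1 | step 10 | (4S,5R)-5-{[tert-butyl(dimethyl)silyl]oxy}-5-(3,4-dimethoxyphenyl)-3-methoxy-4-methylpentan-2-one, both C-3 epimers | CC(=O)C(OC)[C@H](C)[C@@H](O[Si](C)(C)C(C)(C)C)c1ccc(OC)c(OC)c1
F2 | step 10 | (1E,7S,8R)-8-{[tert-butyl(dimethyl)silyl]oxy}-8-(3,4-dimethoxyphenyl)-1,6-dimethoxy-7-methyl-2-(prop-2-en-1-yl)oct-1-ene-3,5-dione, both C-6 epimers | CO/C=C(\CC=C)C(=O)CC(=O)C(OC)[C@H](C)[C@@H](O[Si](C)(C)C(C)(C)C)c1ccc(OC)c(OC)c1
F3 | step 10 | (4R)-4-[(1R,2R)-1-{[tert-butyl(dimethyl)silyl]oxy}-1-(3,4-dimethoxyphenyl)propan-2-yl]-4-methoxy-6-(prop-2-en-1-yl)cyclohex-5-ene-1,3-dione | C=CCC1=C[C@@](OC)([C@H](C)[C@@H](O[Si](C)(C)C(C)(C)C)c2ccc(OC)c(OC)c2)C(=O)CC1=O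
F0 | step 11 | none | none
F4 | step 7 | methyl 2-formylpent-4-enoate | C=CCC(C=O)C(=O)OC
F5 | step 7 | methyl 2-(dimethoxymethyl)pent-4-enoate | C=CCC(C(OC)OC)C(=O)OC
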